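**Assumptions.** Squamatic acid has no stereocentres, so there is no enantiomer issue and the SMILES is fully specified as given. Orsellinic acid (1) and 2,5-dimethylresorcinol (6, β-orcinol) are assumed commercially available.

## Retrosynthetic overview
1. Squamatic acid comes from hydrogenolysis of a ring-B benzyl ester, preceded by Pinnick oxidation of a ring-A 3-formyl group that masks the 3-CO2H.
2. The depside C(=O)–O bond is disconnected to a ring-A salicylic acid (5) and a ring-B phenol (8). This is the **proposed new step**: boron-templated, protecting-group-free coupling.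
3. Ring A is made from orsellinic acid by allyl ester formation, 4-O-methylation, ortho-formylation at C3 and deallylation.
4. Ring B is made from 2,5-dimethylresorcinol by Kolbe–Schmitt carboxylation and benzyl ester formation.
5. Both arenes are already aromatic in the starting materials, so no ring is formed. The two rings are joined only by the ester.

## Route

**Step 1**
Reactants: 1 (orsellinic acid)
Product: 2 (allyl 2,4-dihydroxy-6-methylbenzoate)
Conditions: allyl bromide, NaHCO3, DMF, rt, 16 h
Reagents that add atoms: allyl bromide, C=CCBr
Why: The carboxylate is the only species deprotonated by bicarbonate, so it undergoes SN2 O-alkylation selectively over the phenols.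

**Step 2**
Reactants: 2
Product: 3 (allyl 2-hydroxy-4-methoxy-6-methylbenzoate)
Conditions: MeI (1.05 equiv), K2CO3 (1.1 equiv), acetone, rt, 12 h
Reagents that add atoms: methyl iodide, CI
Why: The 4-OH is the more acidic, non-chelated phenol, whereas the 2-OH is H-bonded to the ester, so Williamson methylation occurs at C4-OH.

**Step 3**
Reactants: 3
Product: 4 (allyl 3-formyl-2-hydroxy-4-methoxy-6-methylbenzoate)
Conditions: (CH2O)n, MgCl2, Et3N, MeCN, 80 °C, 6 h
Reagents that add atoms: paraformaldehyde, C=O
Why: In the Casnati–Skattebøl ortho-formylation, the Mg phenoxide delivers formaldehyde to the only free ortho position of the 2-OH, which is C3 between OH and OMe.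

**Step 4**
Reactants: 4
Product: 5 (3-formyl-2-hydroxy-4-methoxy-6-methylbenzoic acid)
Conditions: Pd(PPh3)4 (5 mol%), potassium 2-ethylhexanoate, THF/EtOAc, rt, 2 h; then 1 M HCl to pH 2
Reagents that add atoms: none
Why: Tsuji–Trost allyl transfer to the carboxylate scavenger removes the ester under neutral conditions that leave the aldehyde and phenol untouched.

**Step 5**
Reactants: 6 (2,5-dimethylresorcinol, Cc1cc(O)c(C)c(O)c1)
Product: 7 (2,4-dihydroxy-3,6-dimethylbenzoic acid)
Conditions: KHCO3, H2O, CO2 (3 atm), 90 °C, 8 h; then HCl, 0 °C
Reagents that add atoms: carbon dioxide, O=C=O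
Why: In the Kolbe–Schmitt carboxylation, 6 is symmetric, so carboxylation ortho to one OH and para to the other gives only the β-orcinol carboxylic acid.

**Step 6**
Reactants: 7
Product: 8 (benzyl 2,4-dihydroxy-3,6-dimethylbenzoate)
Conditions: BnBr, NaHCO3, DMF, rt, 16 h
Reagents that add atoms: benzyl bromide, BrCc1ccccc1
Why: Only the carboxylate is alkylated under these mild conditions, giving a benzyl ester that can later be removed by hydrogenolysis without touching the depside bond.

**Step 7 (key new step)**
Reactants: 5 (3-formyl-2-hydroxy-4-methoxy-6-methylbenzoic acid); 8 (benzyl 2,4-dihydroxy-3,6-dimethylbenzoate)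
Product: 9 (benzyl 4-[(3-formyl-2-hydroxy-4-methoxy-6-methylbenzoyl)oxy]-2-hydroxy-3,6-dimethylbenzoate)
Conditions: (a) 5 (1.0 equiv), 3,5-(CF3)2C6H3B(OH)2 (1.2 equiv), 4 Å MS, PhMe, 80 °C, 2 h; (b) add 8 (1.1 equiv), DMAP (0.3 equiv), i-Pr2NEt (1.5 equiv), MeCN, 50 °C, 16 h; workup with aq. NH4Cl and D-sorbitol
Reagents that add atoms: none (the boron reagent is removed on workup)
Why: Proposed new method: the arylboronic acid condenses with the o-hydroxy acid of 5 to give a 2-aryl-4H-1,3,2-benzodioxaborinin-4-one, which masks the 2-OH (preventing self-esterification into oligomeric depsides) and makes the carboxyl an acyloxyborane-type acyl donor. The more acidic, unhindered 4-OH of 8 then attacks with DMAP assistance, while its 2-OH stays H-bonded to the ester and is flanked by the 3-Me, so esterification is regioselective for 4-OH. Sorbitol strips the boron from the product's 2-O. The closest known chemistry is boron-templated esterification of α-hydroxy acids and boronic-acid-promoted amidation; neither has been shown for salicylic acids with phenols to make depsides, and this avoids 2-OH protection and acid chlorides. No stereocentre is involved.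

**Step 8**
Reactants: 9
Product: 10 (benzyl ester of squamatic acid: 3-carboxy-ring A, ring-B benzyl ester)
Conditions: NaClO2, NaH2PO4, 2-methyl-2-butene, t-BuOH/H2O, rt, 3 h
Reagents that add atoms: sodium chlorite, [Na+].[O-]Cl=O (supplies the O of the new CO2H)
Why: Pinnick oxidation converts the aldehyde to the acid, with the alkene scavenging HOCl so the arene is not chlorinated, and the aryl ester and benzyl ester are stable at this mildly acidic pH.

**Step 9**
Reactants: 10
Product: 11 (squamatic acid)
Conditions: H2 (1 atm), 10% Pd/C, EtOAc/THF, rt, 2 h
Reagents that add atoms: none (hydrogen only)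
Why: Catalytic hydrogenolysis cleaves the benzyl ester to the free acid, releasing toluene, while the aryl ester, methyl ether and phenols are unaffected. Nothing reducible remains, because the aldehyde was oxidised in step 8.

## Compound list
1 | orsellinic acid (2,4-dihydroxy-6-methylbenzoic acid) | Cc1cc(O)cc(O)c1C(=O)O | starting material
2 | allyl 2,4-dihydroxy-6-methylbenzoate | C=CCOC(=O)c1c(C)cc(O)cc1O | intermediate
3 | allyl 2-hydroxy-4-methoxy-6-methylbenzoate | C=CCOC(=O)c1c(C)cc(OC)cc1O | intermediate
4 | allyl 3-formyl-2-hydroxy-4-methoxy-6-methylbenzoate | C=CCOC(=O)c1c(C)cc(OC)c(C=O)c1O | intermediate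
5 | 3-formyl-2-hydroxy-4-methoxy-6-methylbenzoic acid | Cc1cc(OC)c(C=O)c(O)c1C(=O)O | intermediate
6 | 2,5-dimethylresorcinol (β-orcinol) | Cc1cc(O)c(C)c(O)c1 | starting material
7 | 2,4-dihydroxy-3,6-dimethylbenzoic acid | Cc1cc(O)c(C)c(O)c1C(=O)O | intermediate
8 | benzyl 2,4-dihydroxy-3,6-dimethylbenzoate | Cc1cc(O)c(C)c(O)c1C(=O)OCc1ccccc1 | intermediate
9 | benzyl 4-[(3-formyl-2-hydroxy-4-methoxy-6-methylbenzoyl)oxy]-2-hydroxy-3,6-dimethylbenzoate | COc1cc(C)c(C(=O)Oc2cc(C)c(C(=O)OCc3ccccc3)c(O)c2C)c(O)c1C=O | intermediate
10 | 3-carboxy depside benzyl ester | COc1cc(C)c(C(=O)Oc2cc(C)c(C(=O)OCc3ccccc3)c(O)c2C)c(O)c1C(=O)O | intermediate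
11 | squamatic acid (achiral) | COc1cc(C)c(C(=O)Oc2cc(C)c(C(=O)O)c(O)c2C)c(O)c1C(=O)O | target

## Totals
Total steps: 9 (two branches converging at step 7). Longest linear sequence: 7 steps (1 → 2 → 3 → 4 → 5 → 9 → 10 → 11).

## Three steps most likely to fail
1. **Step 7 (proposed new boron-templated coupling).** The acyloxyboron may be too weakly electrophilic toward a hindered phenol, or the hindered 2,6-disubstituted acid may not couple.
   - Fallback (known chemistry, different approach): protect 4 as its 2-O-benzyl ether (BnBr, K2CO3), remove the allyl ester with Pd(0), make the acid chloride ((COCl)2, cat. DMF) and couple it with 8 using pyridine/DMAP (Sargent-type). Then run step 8, and step 9 removes the 2-OBn and the benzyl ester together.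
2. **Step 5 (Kolbe–Schmitt on a Me/OH-flanked position).** Yield may be low, and the product acid decarboxylates easily.
   - Fallback: build ring B from benzyl orsellinate by 4-O-allylation, Casnati formylation at C3, Et3SiH/TFA reduction of CHO to CH3 and Pd(0) deallylation, giving 8 without a free β-orcinol acid.
3. **Step 8 (Pinnick oxidation on an electron-rich depside).** Ring chlorination or partial ester cleavage is possible.
   - Fallback: oxidise the aldehyde at the stage of 4 (Pinnick), re-protect the new 3-CO2H as its benzyl ester (BnBr, NaHCO3), remove the allyl ester, and use that acid in step 7. Step 9 then removes both benzyl esters and the Pinnick step is avoided on the depside.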